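Partner is the charge to watch in this flask: the readings give target and nothing else, and they rise more and more slowly.

- noon: starting material 0.20 M; partner 0.24 M; temperature 100 °C; the very flask that is asked about, followed so far
- flask: starting material 0.20 M; partner 0.240 M; temperature 100 °C; time 8.0 h

noon run (percent of the starting material charged)

| time / min | target / % |
|---|---|
| 30.0 | 18.1 |
| 50.0 | 26.4 |
| 80.0 | 36.3 |
| 120 | 42.5 |
| 180 | 49.4 |
| 240 | 52.2 |
| 360 | 59.2 |

(readings scatter by 1 percentage point)

- what is taken out of target is counted as made
- the analysis behind the earlier runs scatters by 1 percentage point, standard deviation
- additions bring no volume worth counting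
- the earlier runs do not show what temperature does; that part of a forecast is a guess

- Friday's: at 8.0 h raise the temperature by 20 K, then wait 8.0 h
- Sunday's: at 8.0 h add partner, 50.0% of the amount charged, then wait 8.0 h
- Monday's: at 8.0 h take out 90% of the target then present, then wait 8.0 h
- Tuesday's: change nothing and wait 8.0 h more

1. target, in percent of the starting material first charged, at 8.0 h
2. what to do for the largest gain in target; "none" if nothing gains more than 2 percentage points (Friday's / Sunday's / Monday's / Tuesday's / none)
3. target present, with what was taken out counted in, in percent of the starting material first charged, after Friday's
4. target present, with what was taken out counted in, in percent of the starting material first charged, after Tuesday's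

Compare the mean rate over the first 30.0 min with the mean rate between the last two readings:

fall in rate = 10.3

Now suppose target takes starting material and partner one to one. Then the product c(starting material) × c(partner) at the last reading is down by this factor:

fall in product = 4.84

So the rate drops faster than the product does. The readings show no partner, so take this as my assumption: a side route eats partner, and partner is the limiting reagent. Carry one number from the last reading:

c(target) / c(partner charged) = 59.2% × 0.20 M / 0.24 M = 0.493

Call this the partner return, target made per partner charged. Treat an addition as a correction to the flask as it stands, and reckon the correction alone. Sunday's adds 50.0% of the charge, so at the same return: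

gain = 50.0% × 0.240 M × 0.493 / 0.20 M = 30 percentage points

Friday's, Monday's and Tuesday's add no partner, so I commit to Sunday's.

Set beside this flask its neighbour, the same but for 0.60 M of partner. At the same return the neighbour could make 148% of the starting material charged, more than that charge allows. So I expect partner to stop this flask, and starting material to stop the neighbour.

The forecast gave 61%, 61.5% and 63% and chose Monday's, saying “I favour equilibrium or inhibition, so Monday's, without great confidence”.

The flask gives 59.3%, 61.7% after Friday's and 61.4% after Tuesday's, and the best choice is Sunday's.

    starting material ⇌ open intermediate (K = 0.440, k = 0.0347 min⁻¹, Ea = 118 kJ mol⁻¹, ΔH = −26.0 kJ mol⁻¹)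
    partner → second intermediate (k = 1.32 min⁻¹, Ea = 113 kJ mol⁻¹)
    open intermediate + second intermediate → target (k = 0.190 M⁻¹ min⁻¹, Ea = 81.0 kJ mol⁻¹)
    2 second intermediate → homo product (k = 0.0325 M⁻¹ min⁻¹, Ea = 67.0 kJ mol⁻¹)
    (constants at 100 °C)

This flask has 0% of its partner left at 480 min, its return is 0.494, and Sunday's gains 25 points against my 30 points. On the neighbouring flask the same reckoning gives a return of 0.257, about half of the 0.493 read before. Target there reaches 77.2%, against the 148% I reckoned, with homo product at 0.217 M. Partner runs out first there too, standing at 0%, and 16% of the starting material stays unbound.

(The numbers in the tables were generated by integration for an exercise.)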